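I began from an easy step: these flasks carry the same charges and run for the same 2.0 min, so I asked how much of that time each one really works.

common to all: time 2.0 min

|  | substrate | partner | temperature | remark |
|---|---|---|---|---|
| Thursday's | 0.40 M (fed, over 80 s) | 0.440 M | 5 °C | all else is in the flask from the start; the feed brings no volume worth counting |
| Friday's | 0.40 M | 0.440 M | 5 °C | everything together at the start |
| Sunday's | 0.40 M (fed, over 20 s) | 0.440 M | 5 °C | all else is in the flask from the start; the feed brings no volume worth counting |
| Monday's | 0.40 M | 0.440 M (fed, over 80 s) |  | the addition at −15 °C, then warmed to 5 °C; the feed brings no volume worth counting |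
| Saturday's | 0.40 M | 0.440 M |  | everything together at the start at −15 °C, warmed to 5 °C at 80 s |

* the flask that comes out highest in amount of target, in percent of the substrate charged, or "all alike" when all lie within 1.5 percentage points (Thursday's / Friday's / Sunday's / Monday's / Saturday's / all alike)
* target at the end, in percent of the substrate charged, Thursday's
* target at the end, in percent of the substrate charged, Friday's
* target at the end, in percent of the substrate charged, Sunday's
* target at the end, in percent of the substrate charged, Monday's
* target at the end, in percent of the substrate charged, Saturday's

- amounts and yields of target count crystals too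
- given per volume of solution although it is solid: crystals
- all constants are for 5 °C and move with temperature by the activation energies and enthalpies

    partner + intermediate → target (k1 = 0.093 M⁻¹ s⁻¹, Ea1 = 57.0 kJ mol⁻¹)
    substrate ⇌ dormant form (K2 = 4.4, k2 = 0.011 s⁻¹, Ea2 = 85.0 kJ mol⁻¹, ΔH2 = −42.0 kJ mol⁻¹)
    substrate → decomposition product (k3 = 4.5 × 10⁻⁵ s⁻¹, Ea3 = 87.0 kJ mol⁻¹)
    crystals ⇌ target, rate k4*(cs4 - [target]) while solid is left; crystals form when [target] > cs4 (cs4 = 0.15 M, k4 = 0.96 s⁻¹)
    substrate → intermediate (k5 = 0.013 s⁻¹, Ea5 = 82.0 kJ mol⁻¹)
    (constants at 5 °C)

I built up Friday's first. With the main road alone, substrate makes intermediate at 0.013 s⁻¹, and intermediate meets partner held at its charge. That is a pseudo-first-order constant kI, the rate constant of that step times the charged partner, 0.0409 s⁻¹. The usual sum for two first-order steps in a row then gave 69.5% of the substrate as target.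

Next I added the forward loss to the dormant form at 0.011 s⁻¹. Substrate then leaves at kA, 0.0240 s⁻¹, and a share s of 54.2% of it goes towards intermediate, so the figure fell to 47.4%. Decomposition at 4.5 × 10⁻⁵ s⁻¹ runs far slower than that loss, and crystals count as target, so I added neither. I also left out the way back from the dormant form and the fall of partner, which push in opposite directions.

The other flasks needed one new quantity. A steady feed spreads the arrival of substrate over a curve, and I replaced that curve by its mean, the midpoint of the feed. The warm time θ is what remains of the run after that mean arrival, counted in seconds at 5 °C. For Thursday's it is 80.0 s, and for Sunday's 110 s.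

A cold second counts for less. At −15 °C the making of intermediate runs at a fraction 0.0641 of its speed at 5 °C, so 80 s of cold are worth 5.13 s, and Monday's and Saturday's each have θ of 45.1 s.

Putting θ in place of the run time gave 37.9% for Thursday's, 45.7% for Sunday's, 21.9% for Monday's and 21.9% for Saturday's. The longest θ belongs to Friday's.

The forecast also named Friday's, with 34.5% for Thursday's, 45.5% for Friday's, 42.7% for Sunday's, 21.3% for Monday's and 21.7% for Saturday's, on the ground that “slow feeds and the cold 80 s both lose time”. Its Thursday's figure lay lower than mine.

The run gave 34.1% for Thursday's, 45.7% for Friday's, 43.5% for Sunday's, 20.7% for Monday's and 20.8% for Saturday's, with Friday's highest.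

In Friday's, intermediate had a half-life of 0.28 min by its step with partner alone, partner as charged, shorter than the 1.1 min of substrate by the forward step to the dormant form alone. Thursday's θ of 80.0 s had given a figure 3.8 percentage points above the run, and carried to the run dosed over 0.133 min it grows to 116 s, where the same sum gives 46.8% against that run's 44.8%. Friday's highest place gives way to "all alike" when the flasks come within 1.5 points of one another. Left to 20.0 min, Friday's stands at 87.1% and Monday's at 86.0%, 1.1 points apart.

The numbers are assumed; the rest is arithmetic.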